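The central C4'–O–C4 ether is read as the alkoxy oxygen of an ester whose carbonyl carbon is C4'. O4 stays on C4 of the intact all-cis (2R,3R,4R) unit A, and C4' of unit B becomes a benzoate carbonyl. One titanium-methylidene operation then converts that carbonyl into an enol ether and closes the C3'–C4' bond of pyran ring C of unit B by metathesis with a vinyl group on C2', giving a 4'-alkoxy-2H-chromene. The precursor is the ester of the silyl-protected unit A alcohol with an (R)-2-(1-arylallyloxy)benzoic acid. Epoxidation and anti hydride opening of the enol ether then set C3' and C4'.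

Key step: step 18

Remark: TBSO = tert-butyldimethylsilyloxy, TIPSO = triisopropylsilyloxy, L = O,O'-(1,1'-binaphthyl-2,2'-diyl)-N,N-bis(1-phenylethyl)phosphoramidite, TBD = 1,5,7-triazabicyclo[4.4.0]dec-5-ene; unprimed locants belong to unit A, primed ones to unit B.
Remark: the four catechol oxygens carry TIPS groups, because a TBS group next to the phenoxide used in the two etherifications could shift from oxygen to oxygen; the other three oxygens carry TBS; the (Ra,Rc,Rc) ligand is assumed to give the (R)-ether, as with simple aryloxides.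

Step 1
Reactants: 1 2,3,4-trihydroxybenzaldehyde
Product: 2 2-hydroxy-3,4-bis(TIPSO)benzaldehyde
Conditions: TIPSCl (2.2 equiv), imidazole, DMF, 0 °C to rt
Reagents that add atoms: chlorotriisopropylsilane, CC(C)[Si](Cl)(C(C)C)C(C)C
Why: Regioselective silyl ether formation; the 2-OH is held in a hydrogen bond to the aldehyde, so the 4- and 3-hydroxyls should react first.

Step 2
Reactants: 3 methyl (E)-4-hydroxycinnamate
Product: 4 methyl (E)-3-[4-(TBSO)phenyl]acrylate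
Conditions: TBSCl, imidazole, DMF, rt
Reagents that add atoms: tert-butylchlorodimethylsilane, CC(C)(C)[Si](C)(C)Cl
Why: Standard silylation of a phenol.

Step 3
Reactants: 4 methyl (E)-3-[4-(TBSO)phenyl]acrylate
Product: 5 (E)-3-[4-(TBSO)phenyl]prop-2-en-1-ol
Conditions: i-Bu2AlH, CH2Cl2, −78 °C; aq. potassium sodium tartrate
Reagents that add atoms: none
Why: 1,2-Reduction of an enoate to the allylic alcohol with i-Bu2AlH, which leaves the aryl silyl ether and the E alkene untouched.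

Step 4
Reactants: 5 (E)-3-[4-(TBSO)phenyl]prop-2-en-1-ol
Product: 6 tert-butyl (E)-3-[4-(TBSO)phenyl]allyl carbonate
Conditions: Boc2O, DMAP (10 mol %), CH2Cl2, 0 °C to rt
Reagents that add atoms: di-tert-butyl dicarbonate, CC(C)(C)OC(=O)OC(=O)OC(C)(C)C
Why: DMAP-catalysed O-acylation to the allylic carbonate; the tert-butyl carbonate later releases only tert-butoxide, which is too hindered to attack the aryl silyl ethers.

Step 5
Reactants: 2 2-hydroxy-3,4-bis(TIPSO)benzaldehyde; 6 tert-butyl (E)-3-[4-(TBSO)phenyl]allyl carbonate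
Product: 7 (R)-2-{1-[4-(TBSO)phenyl]allyloxy}-3,4-bis(TIPSO)benzaldehyde
Conditions: [Ir(cod)Cl]2 (2 mol %), (Ra,Rc,Rc)-L (4 mol %), TBD (8 mol %, catalyst pre-formed), THF, rt
Reagents that add atoms: none
Why: Iridium-catalysed asymmetric allylic etherification; the aryloxide attacks the aryl-substituted terminus of the allyl-iridium complex, and the ligand sets the centre that becomes C2' (R here, designated S in the target only because C3' later outranks the aryl group).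

Step 6
Reactants: 7 (R)-2-{1-[4-(TBSO)phenyl]allyloxy}-3,4-bis(TIPSO)benzaldehyde
Product: 8 (R)-2-{1-[4-(TBSO)phenyl]allyloxy}-3,4-bis(TIPSO)benzoic acid
Conditions: NaClO2, NaH2PO4, 2-methyl-2-butene, t-BuOH/THF/H2O, 0 °C
Reagents that add atoms: sodium chlorite, [Na+].[O-]Cl=O
Why: Pinnick oxidation gives the acid without an ester-cleavage step; the buffered medium and the chlorine scavenger should spare the vinyl group, the silyl ethers and the allylic aryl ether.

Step 7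
Reactants: 2 2-hydroxy-3,4-bis(TIPSO)benzaldehyde; 6 tert-butyl (E)-3-[4-(TBSO)phenyl]allyl carbonate
Product: 9 (S)-2-{1-[4-(TBSO)phenyl]allyloxy}-3,4-bis(TIPSO)benzaldehyde
Conditions: [Ir(cod)Cl]2 (2 mol %), (Sa,Sc,Sc)-L (4 mol %), TBD (8 mol %, catalyst pre-formed), THF, rt
Reagents that add atoms: none
Why: The same iridium-catalysed allylic etherification with the enantiomeric ligand sets the centre that becomes C2 of unit A (S here, designated R from compound 13 on).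

Step 8
Reactants: 9 (S)-2-{1-[4-(TBSO)phenyl]allyloxy}-3,4-bis(TIPSO)benzaldehyde
Product: 10 (S)-1-[4-(TBSO)phenyl]allyl 2,3-bis(TIPSO)-6-vinylphenyl ether
Conditions: Ph3PCH3Br, KN(SiMe3)2, THF, 0 °C; then 9, −78 °C to rt
Reagents that add atoms: methyltriphenylphosphonium bromide, C[P+](c1ccccc1)(c1ccccc1)c1ccccc1.[Br-]
Why: Wittig methylenation of an aryl aldehyde; no free phenol is present and the ether stereocentre is not acidic enough to be touched by the ylide.

Step 9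
Reactants: 10 (S)-1-[4-(TBSO)phenyl]allyl 2,3-bis(TIPSO)-6-vinylphenyl ether
Product: 11 (S)-2-[4-(TBSO)phenyl]-7,8-bis(TIPSO)-2H-chromene
Conditions: (H2IMes)(PCy3)Cl2Ru=CHPh (second-generation Grubbs catalyst, 5 mol %), CH2Cl2, 40 °C
Reagents that add atoms: none
Why: Ring-closing metathesis of a styrene with an allylic aryl ether is a standard route to 2H-chromenes and does not touch C2.

Step 10
Reactants: 11 (S)-2-[4-(TBSO)phenyl]-7,8-bis(TIPSO)-2H-chromene
Product: 13 (2R,3S)-2-[4-(TBSO)phenyl]-7,8-bis(TIPSO)chroman-3-ol, via 3,4-epoxyflavan 12 (not isolated)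
Conditions: dimethyldioxirane, acetone/CH2Cl2, −40 °C; volatiles removed cold; i-Bu2AlH, CH2Cl2, −78 °C
Reagents that add atoms: dimethyldioxirane, CC1(C)OO1
Why: Epoxidation of the styrene-type C3=C4 bond anti to the 2-aryl group, then Lewis-acid-assisted hydride opening of the aryl epoxide at benzylic C4, should put the oxygen on C3; the C3 configuration is erased in step 11, so a minor cis alcohol would converge.

Step 11
Reactants: 13 (2R,3S)-2-[4-(TBSO)phenyl]-7,8-bis(TIPSO)chroman-3-ol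
Product: 14 (R)-2-[4-(TBSO)phenyl]-7,8-bis(TIPSO)chroman-3-one
Conditions: Dess–Martin periodinane, NaHCO3, CH2Cl2, 0 °C; used crude
Reagents that add atoms: none
Why: Dess–Martin oxidation under buffered, non-enolising conditions should give the flavan-3-one without epimerising C2.

Step 12
Reactants: 14 (R)-2-[4-(TBSO)phenyl]-7,8-bis(TIPSO)chroman-3-one
Product: 15 (2R,3R)-2-[4-(TBSO)phenyl]-7,8-bis(TIPSO)chroman-3-ol
Conditions: LiBH(s-Bu)3, LiBr, THF, −78 °C
Reagents that add atoms: none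
Why: L-Selectride reduction of a flavan-3-one; the bulky hydride approaches anti to the 2-aryl group, so the new 3-OH is cis to it (the usual 2,3-trans to 2,3-cis inversion of flavan-3-ols), which sets C3.

Step 13
Reactants: 15 (2R,3R)-2-[4-(TBSO)phenyl]-7,8-bis(TIPSO)chroman-3-ol
Product: 16 (2R,3R)-3-(TBSO)-2-[4-(TBSO)phenyl]-7,8-bis(TIPSO)chroman
Conditions: TBSOTf, 2,6-lutidine, CH2Cl2, −78 to 0 °C
Reagents that add atoms: tert-butyldimethylsilyl trifluoromethanesulfonate, CC(C)(C)[Si](C)(C)OS(=O)(=O)C(F)(F)F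
Why: Silyl triflate silylation is the standard way to cap a hindered axial secondary alcohol.

Step 14
Reactants: 16 (2R,3R)-3-(TBSO)-2-[4-(TBSO)phenyl]-7,8-bis(TIPSO)chroman
Product: 17 (2R,3R,4S)-3-(TBSO)-2-[4-(TBSO)phenyl]-7,8-bis(TIPSO)chroman-4-ol
Conditions: DDQ, CH2Cl2/H2O, 0 °C to rt
Reagents that add atoms: water, O
Why: DDQ benzylic oxidation; hydride abstraction at C4 gives a cation stabilised by O1 and the para 7-silyloxy group, and water adds trans to the 3-silyloxy group (known C4 functionalisation of protected flavan-3-ols); over-oxidation to ketone 18 would be harmless.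

Step 15
Reactants: 17 (2R,3R,4S)-3-(TBSO)-2-[4-(TBSO)phenyl]-7,8-bis(TIPSO)chroman-4-ol
Product: 18 (2R,3S)-3-(TBSO)-2-[4-(TBSO)phenyl]-7,8-bis(TIPSO)chroman-4-one
Conditions: Dess–Martin periodinane, NaHCO3, CH2Cl2, 0 °C
Reagents that add atoms: none
Why: Dess–Martin oxidation of the benzylic alcohol under buffered conditions should keep the epimerisable 2,3-cis silyloxy ketone intact.

Step 16
Reactants: 18 (2R,3S)-3-(TBSO)-2-[4-(TBSO)phenyl]-7,8-bis(TIPSO)chroman-4-one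
Product: 19 (2R,3R,4R)-3-(TBSO)-2-[4-(TBSO)phenyl]-7,8-bis(TIPSO)chroman-4-ol
Conditions: NaBH4, CeCl3·7H2O, MeOH/THF, −78 °C
Reagents that add atoms: none
Why: Luche-type borohydride reduction; the 3-silyloxy group of the 2,3-cis ketone is axial and hydride attacks C4 anti to it (Felkin–Anh), so the 4-OH ends cis to both neighbours, which sets C4 and leaves it as the only free hydroxyl.

Step 17
Reactants: 19 (2R,3R,4R)-3-(TBSO)-2-[4-(TBSO)phenyl]-7,8-bis(TIPSO)chroman-4-ol; 8 (R)-2-{1-[4-(TBSO)phenyl]allyloxy}-3,4-bis(TIPSO)benzoic acid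
Product: 20 (2R,3S,4R)-3-(TBSO)-2-[4-(TBSO)phenyl]-7,8-bis(TIPSO)chroman-4-yl (R)-2-{1-[4-(TBSO)phenyl]allyloxy}-3,4-bis(TIPSO)benzoate
Conditions: 2-methyl-6-nitrobenzoic anhydride, DMAP, Et3N, CH2Cl2, rt
Reagents that add atoms: none
Why: Shiina esterification (mixed anhydride, DMAP acyl transfer) under basic conditions; the C4–O bond of 19 is not broken, so the all-cis configuration is retained and the benzylic centre is never ionised.

Step 18
Reactants: 20 (2R,3S,4R)-3-(TBSO)-2-[4-(TBSO)phenyl]-7,8-bis(TIPSO)chroman-4-yl (R)-2-{1-[4-(TBSO)phenyl]allyloxy}-3,4-bis(TIPSO)benzoate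
Product: 22 4'-alkoxy-2H-chromene dimer: ether of 19 at O4 to C4' of the (R)-2-[4-(TBSO)phenyl]-7,8-bis(TIPSO)-2H-chromen-4-yl group, via 1-arylvinyl ether 21 (not isolated)
Conditions: Cp2Ti(CH2)ClAlMe2 (4 equiv), pyridine (cat.), THF, 0 °C to rt, then 60 °C; aq. NaOH
Reagents that add atoms: none
Why: Cp2Ti=CH2, released from the reagent by pyridine, first methylenates the only ester carbonyl of 20 ([2+2] cycloaddition and cycloreversion, the oxygen leaving as titanocene oxide) to give α-alkoxystyrene 21; a second equivalent adds to the terminal vinyl group, and loss of ethylene from the titanacyclobutane leaves a titanium alkylidene at C3'. Intramolecular [2+2] cycloaddition of this alkylidene with the enol ether C=CH2 and cycloreversion close the six-membered pyran ring C of unit B as a ring-closing metathesis that forms the endocyclic C3'=C4' bond, which is the known titanium-methylidene cyclisation of olefinic esters to cyclic enol ethers. No stereocentre is created; C4 keeps its configuration because its C–O bond is never broken, and C2' is only a spectator allylic ether carbon. The step needs chemoselective attack on the ester in the presence of seven silyl ethers and survival of the acid-labile C2' aryl allyl ether; the absence of any other carbonyl, the pyridine buffer for the aluminium Lewis acid and the moderate temperature should secure this. The closure is helped by the ortho relationship of the two reacting arms on the benzene ring and by conjugation of the new enol ether with that ring.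

Step 19
Reactants: 22 4'-alkoxy-2H-chromene dimer
Product: 24 heptasilyl ether of the target with free 3'-OH (unit A 2R,3R,4R; unit B 2'S,3'R,4'R), via epoxy ether 23 (not isolated)
Conditions: dimethyldioxirane, acetone/CH2Cl2, −78 °C; volatiles removed cold; Et3SiH (10 equiv), BF3·OEt2 (1.1 equiv), CH2Cl2, −78 °C; Et3N quench
Reagents that add atoms: dimethyldioxirane, CC1(C)OO1
Why: Dimethyldioxirane should epoxidise the electron-rich enol ether anti to the C2' aryl group (sets C3'), and BF3-assisted opening of the epoxy ether at the more substituted benzylic C4' with Et3SiH (ionic hydrogenation of an epoxide) should deliver hydride with inversion, trans to the C3' oxygen as nucleophiles usually enter at C4 of 2,3-trans flavan-3-ols (sets C4').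

Step 20
Reactants: 24 heptasilyl ether of the target with free 3'-OH
Product: 25 (2R,3R,4R)-4-{[(2S,3R,4R)-3,7,8-trihydroxy-2-(4-hydroxyphenyl)chroman-4-yl]oxy}-2-(4-hydroxyphenyl)chroman-3,7,8-triol (CNP0241481.1)
Conditions: Bu4NF, AcOH (1:1), THF, 0 °C to rt, argon
Reagents that add atoms: none
Why: Acetic-acid-buffered fluoride desilylation removes the four aryl TIPS, two aryl TBS and one secondary TBS ethers without strong acid or base, so the benzylic C4–O–C4' ether and the oxidation-prone trihydroxylated rings should survive.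

Compound list
1 | 2,3,4-trihydroxybenzaldehyde | O=Cc1ccc(O)c(O)c1O | starting material
2 | 2-hydroxy-3,4-bis(TIPSO)benzaldehyde | O=Cc1ccc(O[Si](C(C)C)(C(C)C)C(C)C)c(O[Si](C(C)C)(C(C)C)C(C)C)c1O | intermediate
3 | methyl (E)-4-hydroxycinnamate | COC(=O)/C=C/c1ccc(O)cc1 | starting material
4 | methyl (E)-3-[4-(TBSO)phenyl]acrylate | COC(=O)/C=C/c1ccc(O[Si](C)(C)C(C)(C)C)cc1 | intermediate
5 | (E)-3-[4-(TBSO)phenyl]prop-2-en-1-ol | OC/C=C/c1ccc(O[Si](C)(C)C(C)(C)C)cc1 | intermediate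
6 | tert-butyl (E)-3-[4-(TBSO)phenyl]allyl carbonate | CC(C)(C)OC(=O)OC/C=C/c1ccc(O[Si](C)(C)C(C)(C)C)cc1 | intermediate
7 | (R)-2-{1-[4-(TBSO)phenyl]allyloxy}-3,4-bis(TIPSO)benzaldehyde | O=Cc1ccc(O[Si](C(C)C)(C(C)C)C(C)C)c(O[Si](C(C)C)(C(C)C)C(C)C)c1O[C@H](C=C)c1ccc(O[Si](C)(C)C(C)(C)C)cc1 | intermediate
8 | (R)-2-{1-[4-(TBSO)phenyl]allyloxy}-3,4-bis(TIPSO)benzoic acid | OC(=O)c1ccc(O[Si](C(C)C)(C(C)C)C(C)C)c(O[Si](C(C)C)(C(C)C)C(C)C)c1O[C@H](C=C)c1ccc(O[Si](C)(C)C(C)(C)C)cc1 | intermediate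
9 | (S)-2-{1-[4-(TBSO)phenyl]allyloxy}-3,4-bis(TIPSO)benzaldehyde | O=Cc1ccc(O[Si](C(C)C)(C(C)C)C(C)C)c(O[Si](C(C)C)(C(C)C)C(C)C)c1O[C@@H](C=C)c1ccc(O[Si](C)(C)C(C)(C)C)cc1 | intermediate
10 | (S)-1-[4-(TBSO)phenyl]allyl 2,3-bis(TIPSO)-6-vinylphenyl ether | C=Cc1ccc(O[Si](C(C)C)(C(C)C)C(C)C)c(O[Si](C(C)C)(C(C)C)C(C)C)c1O[C@@H](C=C)c1ccc(O[Si](C)(C)C(C)(C)C)cc1 | intermediate
11 | (S)-2-[4-(TBSO)phenyl]-7,8-bis(TIPSO)-2H-chromene | CC(C)(C)[Si](C)(C)Oc1ccc([C@H]2Oc3c(ccc(O[Si](C(C)C)(C(C)C)C(C)C)c3O[Si](C(C)C)(C(C)C)C(C)C)C=C2)cc1 | intermediate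
12 | 3,4-epoxide of 11, oxirane oxygen trans to the 2-aryl group | CC(C)(C)[Si](C)(C)Oc1ccc([C@H]2Oc3c(ccc(O[Si](C(C)C)(C(C)C)C(C)C)c3O[Si](C(C)C)(C(C)C)C(C)C)[C@@H]3O[C@H]23)cc1 | intermediate
13 | (2R,3S)-2-[4-(TBSO)phenyl]-7,8-bis(TIPSO)chroman-3-ol (2,3-trans) | CC(C)(C)[Si](C)(C)Oc1ccc([C@H]2Oc3c(ccc(O[Si](C(C)C)(C(C)C)C(C)C)c3O[Si](C(C)C)(C(C)C)C(C)C)C[C@@H]2O)cc1 | intermediate
14 | (R)-2-[4-(TBSO)phenyl]-7,8-bis(TIPSO)chroman-3-one | CC(C)(C)[Si](C)(C)Oc1ccc([C@H]2Oc3c(ccc(O[Si](C(C)C)(C(C)C)C(C)C)c3O[Si](C(C)C)(C(C)C)C(C)C)CC2=O)cc1 | intermediate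
15 | (2R,3R)-2-[4-(TBSO)phenyl]-7,8-bis(TIPSO)chroman-3-ol (2,3-cis) | CC(C)(C)[Si](C)(C)Oc1ccc([C@H]2Oc3c(ccc(O[Si](C(C)C)(C(C)C)C(C)C)c3O[Si](C(C)C)(C(C)C)C(C)C)C[C@H]2O)cc1 | intermediate
16 | (2R,3R)-3-(TBSO)-2-[4-(TBSO)phenyl]-7,8-bis(TIPSO)chroman | CC(C)(C)[Si](C)(C)Oc1ccc([C@H]2Oc3c(ccc(O[Si](C(C)C)(C(C)C)C(C)C)c3O[Si](C(C)C)(C(C)C)C(C)C)C[C@H]2O[Si](C)(C)C(C)(C)C)cc1 | intermediate
17 | (2R,3R,4S)-3-(TBSO)-2-[4-(TBSO)phenyl]-7,8-bis(TIPSO)chroman-4-ol (2,3-cis-3,4-trans) | CC(C)(C)[Si](C)(C)Oc1ccc([C@H]2Oc3c(ccc(O[Si](C(C)C)(C(C)C)C(C)C)c3O[Si](C(C)C)(C(C)C)C(C)C)[C@H](O)[C@H]2O[Si](C)(C)C(C)(C)C)cc1 | intermediate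
18 | (2R,3S)-3-(TBSO)-2-[4-(TBSO)phenyl]-7,8-bis(TIPSO)chroman-4-one (2,3-cis) | CC(C)(C)[Si](C)(C)Oc1ccc([C@H]2Oc3c(ccc(O[Si](C(C)C)(C(C)C)C(C)C)c3O[Si](C(C)C)(C(C)C)C(C)C)C(=O)[C@H]2O[Si](C)(C)C(C)(C)C)cc1 | intermediate
19 | (2R,3R,4R)-3-(TBSO)-2-[4-(TBSO)phenyl]-7,8-bis(TIPSO)chroman-4-ol (all-cis unit A alcohol) | CC(C)(C)[Si](C)(C)Oc1ccc([C@H]2Oc3c(ccc(O[Si](C(C)C)(C(C)C)C(C)C)c3O[Si](C(C)C)(C(C)C)C(C)C)[C@@H](O)[C@H]2O[Si](C)(C)C(C)(C)C)cc1 | intermediate
20 | ester of 19 (through O4) with acid 8; precursor of the key step | CC(C)(C)[Si](C)(C)Oc1ccc([C@H]2Oc3c(ccc(O[Si](C(C)C)(C(C)C)C(C)C)c3O[Si](C(C)C)(C(C)C)C(C)C)[C@@H](OC(=O)c3ccc(O[Si](C(C)C)(C(C)C)C(C)C)c(O[Si](C(C)C)(C(C)C)C(C)C)c3O[C@H](C=C)c3ccc(O[Si](C)(C)C(C)(C)C)cc3)[C@H]2O[Si](C)(C)C(C)(C)C)cc1 | intermediate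
21 | 1-arylvinyl ether: 20 with the ester C=O replaced by C=CH2 | CC(C)(C)[Si](C)(C)Oc1ccc([C@H]2Oc3c(ccc(O[Si](C(C)C)(C(C)C)C(C)C)c3O[Si](C(C)C)(C(C)C)C(C)C)[C@@H](OC(=C)c3ccc(O[Si](C(C)C)(C(C)C)C(C)C)c(O[Si](C(C)C)(C(C)C)C(C)C)c3O[C@H](C=C)c3ccc(O[Si](C)(C)C(C)(C)C)cc3)[C@H]2O[Si](C)(C)C(C)(C)C)cc1 | intermediate
22 | 4'-alkoxy-2H-chromene (flav-3-ene enol ether) dimer; product of the key step | CC(C)(C)[Si](C)(C)Oc1ccc([C@H]2Oc3c(ccc(O[Si](C(C)C)(C(C)C)C(C)C)c3O[Si](C(C)C)(C(C)C)C(C)C)[C@@H](OC3=C[C@H](c4ccc(O[Si](C)(C)C(C)(C)C)cc4)Oc4c(O[Si](C(C)C)(C(C)C)C(C)C)c(O[Si](C(C)C)(C(C)C)C(C)C)ccc43)[C@H]2O[Si](C)(C)C(C)(C)C)cc1 | intermediate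
23 | 3',4'-epoxide of 22, oxirane oxygen trans to the C2' aryl group | CC(C)(C)[Si](C)(C)Oc1ccc([C@H]2Oc3c(ccc(O[Si](C(C)C)(C(C)C)C(C)C)c3O[Si](C(C)C)(C(C)C)C(C)C)[C@@H](O[C@]34O[C@H]3[C@H](c5ccc(O[Si](C)(C)C(C)(C)C)cc5)Oc3c(O[Si](C(C)C)(C(C)C)C(C)C)c(O[Si](C(C)C)(C(C)C)C(C)C)ccc34)[C@H]2O[Si](C)(C)C(C)(C)C)cc1 | intermediate
24 | heptasilyl ether of the target with free 3'-OH | CC(C)(C)[Si](C)(C)Oc1ccc([C@H]2Oc3c(ccc(O[Si](C(C)C)(C(C)C)C(C)C)c3O[Si](C(C)C)(C(C)C)C(C)C)[C@@H](O[C@@H]3c4ccc(O[Si](C(C)C)(C(C)C)C(C)C)c(O[Si](C(C)C)(C(C)C)C(C)C)c4O[C@@H](c4ccc(O[Si](C)(C)C(C)(C)C)cc4)[C@@H]3O)[C@H]2O[Si](C)(C)C(C)(C)C)cc1 | intermediate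
25 | CNP0241481.1 | Oc1ccc([C@H]2Oc3c(ccc(O)c3O)[C@@H](O[C@@H]3c4ccc(O)c(O)c4O[C@@H](c4ccc(O)cc4)[C@@H]3O)[C@H]2O)cc1 | target

Total step count: 20.
Longest linear sequence: 17 steps (3 → 4 → 5 → 6 → 9 → 10 → 11 → 13 → 14 → 15 → 16 → 17 → 18 → 19 → 20 → 22 → 24 → 25).

Steps most likely to fail

Step 18. The sequence may stall after carbonyl methylenation because the hindered enol ether is not engaged by the titanium alkylidene, or the aluminium Lewis acid may ionise the C2' aryl allyl ether and erode its configuration. The fallback sets out from 20 and returns at 22. Methylenation alone with Cp2TiMe2 (toluene, 65 °C) gives the enol ether 21 as an isolated compound (already in the list; no new compound, F0). Ring-closing metathesis of 21 with a defined alkylidene catalyst, Mo(N-2,6-i-Pr2C6H3)(CHCMe2Ph)[OCMe(CF3)2]2 or the second-generation Grubbs catalyst, then closes ring C to 22.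

Step 19. Hydride may arrive on the wrong face of C4', the C4' oxocarbenium ion may shed unit A by fragmentation, or the Lewis acid may cleave the benzylic ether. The fallback sets out from 22 and returns at 24. Epoxy ether 23 is made as before and, without silane, is left to rearrange (toluene, rt, or MgBr2·OEt2 at low temperature) by the known epoxy ether to α-alkoxy ketone 1,2-hydride shift. The hydrogen moves suprafacially from C3' to C4' on the face opposite the oxirane oxygen and gives the 4'-alkoxyflavan-3'-one F1 with C4' already correct. Reduction with NaBH4/CeCl3, hydride entering anti to the 4'-alkoxy group (Felkin–Anh), then gives the 3'-alcohol 24.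

Step 5 (step 7 carries the same exposure). Carbon–oxygen bond formation at the hindered, chelated phenoxide may be slow, branched selectivity or enantioselectivity may erode, or a silyl group may shift. The fallback sets out from 2 and returns at 7 by a stereospecific SN2 route. Commercial 3-chloro-1-(4-hydroxyphenyl)propan-1-one is silylated to 3-chloro-1-[4-(TBSO)phenyl]propan-1-one F2. This is reduced with the (R)-Me-CBS oxazaborolidine and BH3·SMe2 to (S)-3-chloro-1-[4-(TBSO)phenyl]propan-1-ol F3. Mitsunobu etherification with 2 (PPh3, DIAD, inversion) gives (R)-2-{3-chloro-1-[4-(TBSO)phenyl]propoxy}-3,4-bis(TIPSO)benzaldehyde F4. NaI in acetone gives (R)-2-{3-iodo-1-[4-(TBSO)phenyl]propoxy}-3,4-bis(TIPSO)benzaldehyde F5, and E2 elimination with DBU gives the vinyl group of 7.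

Further compounds
F0 | step 18 | none | none
F1 | step 19 | 4'-alkoxyflavan-3'-one: 24 with C3'=O in place of C3'H–OH (4'-H cis to the 2'-aryl group) | CC(C)(C)[Si](C)(C)Oc1ccc([C@H]2Oc3c(ccc(O[Si](C(C)C)(C(C)C)C(C)C)c3O[Si](C(C)C)(C(C)C)C(C)C)[C@@H](O[C@@H]3c4ccc(O[Si](C(C)C)(C(C)C)C(C)C)c(O[Si](C(C)C)(C(C)C)C(C)C)c4O[C@@H](c4ccc(O[Si](C)(C)C(C)(C)C)cc4)C3=O)[C@H]2O[Si](C)(C)C(C)(C)C)cc1
F2 | step 5 | 3-chloro-1-[4-(TBSO)phenyl]propan-1-one | O=C(CCCl)c1ccc(O[Si](C)(C)C(C)(C)C)cc1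
F3 | step 5 | (S)-3-chloro-1-[4-(TBSO)phenyl]propan-1-ol | O[C@@H](CCCl)c1ccc(O[Si](C)(C)C(C)(C)C)cc1
F4 | step 5 | (R)-2-{3-chloro-1-[4-(TBSO)phenyl]propoxy}-3,4-bis(TIPSO)benzaldehyde | O=Cc1ccc(O[Si](C(C)C)(C(C)C)C(C)C)c(O[Si](C(C)C)(C(C)C)C(C)C)c1O[C@H](CCCl)c1ccc(O[Si](C)(C)C(C)(C)C)cc1
F5 | step 5 | (R)-2-{3-iodo-1-[4-(TBSO)phenyl]propoxy}-3,4-bis(TIPSO)benzaldehyde | O=Cc1ccc(O[Si](C(C)C)(C(C)C)C(C)C)c(O[Si](C(C)C)(C(C)C)C(C)C)c1O[C@H](CCI)c1ccc(O[Si](C)(C)C(C)(C)C)cc1
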